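Late times worried me: in the larch run, target plus starting material still came to 97.0% at 2.08 d but to 82.0% at 4.00 d, so material was leaving that pair, and this recipe allows 6.0 d. I decided to keep the charge and change the stop, so the next run needed a stopping time.

the same everywhere: starting material 0.51 M
- alder: second substrate 2 equiv; free catalyst 0.5 mol%; the very flask that is asked about, followed so far
- larch: second substrate 2 equiv; free catalyst 0.34 mol%; run made earlier
- flask: second substrate 2.00 equiv; free catalyst 0.5 mol%; time 6.0 d

alder run (percent of the starting material charged)

| time / h | target / % | starting material / % |
|---|---|---|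
| 10.0 | 28 | 72 |
| 15.0 | 41 | 61 |
| 25.0 | 65 | 36 |
| 40.0 | 91 | 3 |

larch run (percent of the starting material charged)

| time / d | target / % | starting material / % |
|---|---|---|
| 0.417 | 18 | 80 |
| 1.04 | 46 | 54 |
| 2.08 | 84 | 13 |
| 4.00 | 80 | 2 |

(scatter of a reading: 1.5 percentage points)

- the best time, 6.0 d at the latest, for target
- the amount of target, in percent of the starting material charged, at that time
- earliest time at which at least nineteen twentieths of that best amount are there, in d
- latest time at which they still are, in d



I counted turnovers. In the alder run, starting material fell from 72% to 36% between 10.0 h and 25.0 h, which at 0.5 mol% reads as 4.80 h⁻¹, my turnover frequency, the starting material consumed per hour per catalyst charged. The larch run, with less catalyst, read 4.94 h⁻¹, so I carried the alder figure.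

The flask needed 200 turnovers to use its starting material, which meant 1.74 d at that frequency, while the 6.0 d allowed held 691. I committed to stopping near 1.74 d and watching the last of the starting material.

The forecast gave 91.5% at 1.75 d, with the window from 1.57 d to 2.2 d, and it read from the two runs that “rate scales with catalyst loading”.

The flask gave 93.7% at 1.81 d, with the window from 1.54 d to 2.17 d, so the forecast held within its margins. In the flask at 0.600 d, catalyst intermediate A, the resting state at that moment, held 88.7% of the catalyst, free catalyst 6.81% and catalyst intermediate B 4.49%.

    target + free catalyst ⇌ isomer of the product + free catalyst, rate k1*[free catalyst]*[target] forward; the back reaction follows from the equilibrium constant (K = 1.50, k = 3.80 L mol⁻¹ h⁻¹)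
    second substrate + free catalyst ⇌ catalyst intermediate B (K = 0.760 L mol⁻¹, k = 2300 L mol⁻¹ h⁻¹)
    starting material + free catalyst ⇌ catalyst intermediate A (K = 490 L mol⁻¹, k = 270 L mol⁻¹ h⁻¹)
    catalyst intermediate B → free catalyst + second product (k = 90.0 h⁻¹)
    catalyst intermediate A → free catalyst + target (k = 5.90 h⁻¹)

With 0.12 mol% of free catalyst, 4.80 h⁻¹ over 6.0 d counted to 82.9% of the starting material consumed. That neighbour flask ended with 85.1% of target and 13.0% of starting material left.

All runs were computed with constants of no real substance, noise included.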